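## Retrosynthetic overview

1. The epoxy aldehyde comes from the (13R,14R)-epoxy alcohol by oxidation, and that from the E-allylic alcohol by Sharpless epoxidation; the 3α-acetate comes from a 3-ketone.
2. C4 (Me/CO2Me) and C5–H come from one dissolving-metal reductive methylation of a cross-conjugated dienone keto ester.
3. Key disconnection C9–C10: oxidative dearomatizing cyclization of a salicylate carrying a meta-tethered Z-allylsilane. It closes ring B on the arene (future ring A) and sets C9, C10 and the C8 methylidene at once.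
4. The cyclization substrate comes from benzylic alkylation of methyl 6-hydroxy-2,3-dimethylbenzoate (from 2,3-dimethylbenzoic acid) with a 2-(silylmethyl)allyl bromide made from geraniol (ozonolysis, Wittig).
5. Ring order: ring A is the benzene ring of the feedstock, ring B is formed in the key step, the oxirane comes last.

Positions are given in labdane numbering: C3 carries the oxygen, C4 the ester, C10 the angular methyl, C8=C17 the methylidene, C13–C15 the end of the side chain.

Assumption: the (R,R)-configured λ3-iodane of step 10 is taken to give the (4aR,5S)-dienone; if the opposite sense is found, its (S,S) antipode is used without other change.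

## Route

Step 1
Reactants: 1 2,3-dimethylbenzoic acid
Product: 2 6-hydroxy-2,3-dimethylbenzoic acid
Conditions: Pd(OAc)2 (10 mol %), KOAc, 1,4-benzoquinone, O2 (1 atm), DMA, 115 °C
Reagents that add atoms: dioxygen O=O
Why: Carboxylate-directed C–H hydroxylation: the carboxylate guides divalent palladium to the only free ortho C–H and O2 supplies the oxygen; no stereocentre is formed.

Step 2
Reactants: 2 6-hydroxy-2,3-dimethylbenzoic acid
Product: 3 methyl 6-hydroxy-2,3-dimethylbenzoate
Conditions: MeI, KHCO3, DMF, 25 °C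
Reagents that add atoms: iodomethane CI
Why: SN2 esterification of the carboxylate; KHCO3 does not ionise the hydrogen-bonded phenol, and acid-catalysed esterification would be blocked by the two ortho substituents.

Step 3
Reactants: 4 ethyl (triphenyl-λ5-phosphanylidene)acetate (2 equiv)
Product: 5 ethyl 2-(triphenyl-λ5-phosphanylidene)-3-(trimethylsilyl)propanoate
Conditions: Me3SiCH2I, toluene, 100 °C; phosphonium salt filtered off
Reagents that add atoms: (iodomethyl)trimethylsilane C[Si](C)(C)CI
Why: Ylide C-alkylation followed by transylidation: the stabilised ylide displaces iodide and the second equivalent of 4 deprotonates the resulting phosphonium salt.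

Step 4
Reactants: 6 geraniol
Product: 7 tert-butyl{[(2E)-3,7-dimethylocta-2,6-dien-1-yl]oxy}dimethylsilane
Conditions: TBSCl, imidazole, DMF, 25 °C
Reagents that add atoms: tert-butyl(chloro)dimethylsilane CC(C)(C)[Si](C)(C)Cl
Why: Silyl ether protection of the primary alcohol; the ether is chosen to survive ylide, hydride, amide base, the λ3-iodane and Li/NH3.

Step 5
Reactants: 7 tert-butyl{[(2E)-3,7-dimethylocta-2,6-dien-1-yl]oxy}dimethylsilane
Product: 8 (4E)-6-{[tert-butyl(dimethyl)silyl]oxy}-4-methylhex-4-enal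
Conditions: O3 (0.95 equiv), pyridine (3 equiv), CH2Cl2, −78 °C
Reagents that add atoms: ozone [O-][O+]=O
Why: Chemoselective ozonolysis: electrophilic ozone cleaves the electron-richer isopropylidene alkene and spares the alkene deactivated by the allylic silyloxy group, pyridine turning the carbonyl oxide directly into the aldehyde.

Step 6
Reactants: 8 (4E)-6-{[tert-butyl(dimethyl)silyl]oxy}-4-methylhex-4-enal; 5 ethyl 2-(triphenyl-λ5-phosphanylidene)-3-(trimethylsilyl)propanoate
Product: 9 ethyl (2Z,6E)-8-{[tert-butyl(dimethyl)silyl]oxy}-6-methyl-2-[(trimethylsilyl)methyl]octa-2,6-dienoate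
Conditions: toluene, 90 °C
Reagents that add atoms: none
Why: Wittig olefination with a stabilised α-substituted ylide, which places the ester trans to the aldehyde chain, so CH2SiMe3 ends up cis to the chain (2Z), the geometry that later fixes C9.

Step 7
Reactants: 9 ethyl (2Z,6E)-8-{[tert-butyl(dimethyl)silyl]oxy}-6-methyl-2-[(trimethylsilyl)methyl]octa-2,6-dienoate
Product: 10 (2Z,6E)-8-{[tert-butyl(dimethyl)silyl]oxy}-6-methyl-2-[(trimethylsilyl)methyl]octa-2,6-dien-1-ol
Conditions: i-Bu2AlH (2.5 equiv), CH2Cl2, −78 °C; aq. KNaC4H4O6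
Reagents that add atoms: none
Why: 1,2-Reduction of the enoate to the allylic alcohol by the aluminium hydride at low temperature; allylsilane and silyl ether are inert.

Step 8
Reactants: 10 (2Z,6E)-8-{[tert-butyl(dimethyl)silyl]oxy}-6-methyl-2-[(trimethylsilyl)methyl]octa-2,6-dien-1-ol
Product: 11 {(2E,6E)-2-(bromomethyl)-8-{[tert-butyl(dimethyl)silyl]oxy}-6-methylocta-2,6-dien-1-yl}(trimethyl)silane
Conditions: CBr4, PPh3, 2,6-lutidine, CH2Cl2, −20 to 0 °C
Reagents that add atoms: tetrabromomethane BrC(Br)(Br)Br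
Why: Appel reaction: bromide displaces the alkoxyphosphonium at the primary carbon under buffered neutral conditions that spare the acid-labile allylsilane and keep the alkene geometry (CH2SiMe3 still cis to the chain).

Step 9
Reactants: 3 methyl 6-hydroxy-2,3-dimethylbenzoate; 11 {(2E,6E)-2-(bromomethyl)-8-{[tert-butyl(dimethyl)silyl]oxy}-6-methylocta-2,6-dien-1-yl}(trimethyl)silane
Product: 13 methyl 2-{(3Z,7E)-9-{[tert-butyl(dimethyl)silyl]oxy}-7-methyl-3-[(trimethylsilyl)methyl]nona-3,7-dien-1-yl}-6-hydroxy-3-methylbenzoate, via dilithium dianion 12 (not isolated)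
Conditions: LiN(i-Pr)2 (2.4 equiv), THF, −78 to −30 °C; then 11, −78 to 0 °C; aq. NH4Cl
Reagents that add atoms: none
Why: Lateral lithiation of an ortho-toluate and SN2 alkylation: after phenoxide formation the second equivalent of base deprotonates only the methyl ortho to the ester (extended enolate held planar by the Li-bridged phenoxide), and this benzylic carbanion displaces the primary allylic bromide to make the C6–C7 bond.

Step 10
Reactants: 13 methyl 2-{(3Z,7E)-9-{[tert-butyl(dimethyl)silyl]oxy}-7-methyl-3-[(trimethylsilyl)methyl]nona-3,7-dien-1-yl}-6-hydroxy-3-methylbenzoate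
Product: 14 methyl (4aR,5S)-5-{(3E)-5-{[tert-butyl(dimethyl)silyl]oxy}-3-methylpent-3-en-1-yl}-4a-methyl-6-methylidene-2-oxo-2,4a,5,6,7,8-hexahydronaphthalene-1-carboxylate
Conditions: (R,R)-2-(diacetoxyiodo)-1,3-bis[1-(mesitylcarbamoyl)ethoxy]benzene (1.2 equiv; made beforehand from the commercial iodoarene with NaBO3·4H2O in AcOH), CH2Cl2/(CF3)2CHOH 4:1, −40 °C
Reagents that add atoms: none
Why: Proposed new method: ligand exchange binds the phenol oxygen to the chiral trivalent-iodine centre, and the γ-carbon (C9) of the Z-allylsilane attacks the para carbon C10 through a six-membered chair transition state (the ortho carbon is blocked and deactivated by the ester), the β-silyl cation then losing Me3Si to give the C8 methylidene; the chair places the chain equatorial and anti to the C10 methyl's partner hydrogen (C9 S relative to C10 R), while the lactamide arms of the iodane shield one arene face to set the absolute sense; the closest known chemistry is the racemic oxidative Hosomi–Sakurai dearomatization of para-alkylphenols with allylsilanes using PhI(OAc)2 in (CF3)2CHOH, together with the enantioselective Kita-type dearomatizing spirocyclizations of phenols by the same lactate-derived aryl-λ3-iodanes.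

Step 11
Reactants: 14 methyl (4aR,5S)-5-{(3E)-5-{[tert-butyl(dimethyl)silyl]oxy}-3-methylpent-3-en-1-yl}-4a-methyl-6-methylidene-2-oxo-2,4a,5,6,7,8-hexahydronaphthalene-1-carboxylate
Product: 16 methyl (1R,4aR,5S,8aR)-5-{(3E)-5-{[tert-butyl(dimethyl)silyl]oxy}-3-methylpent-3-en-1-yl}-1,4a-dimethyl-6-methylidene-2-oxodecahydronaphthalene-1-carboxylate, via lithium enolate 15 (not isolated)
Conditions: Li (5 equiv), t-BuOH (3 equiv), NH3/THF, −78 °C (14 added to the blue solution); isoprene; then MeI (10 equiv), −78 to −33 °C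
Reagents that add atoms: iodomethane CI
Why: Birch-type dissolving-metal reduction with enolate trapping (reductive alkylation): electron transfer reduces first the alkylidene β-keto ester and then the remaining enone, each carbanion being protonated by t-BuOH, leaving the β-keto ester enolate 15, which resists further reduction; C5–H is delivered axially, anti to the C10 methyl (trans ring fusion), and MeI enters from the α face away from the axial C10 methyl, so the ester becomes axial (4β) and the new methyl equatorial.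

Step 12
Reactants: 16 methyl (1R,4aR,5S,8aR)-5-{(3E)-5-{[tert-butyl(dimethyl)silyl]oxy}-3-methylpent-3-en-1-yl}-1,4a-dimethyl-6-methylidene-2-oxodecahydronaphthalene-1-carboxylate
Product: 17 methyl (1R,2R,4aR,5S,8aR)-5-{(3E)-5-{[tert-butyl(dimethyl)silyl]oxy}-3-methylpent-3-en-1-yl}-2-hydroxy-1,4a-dimethyl-6-methylidenedecahydronaphthalene-1-carboxylate
Conditions: LiBH(s-Bu)3 (1.5 equiv), THF, −78 °C; aq. NH4Cl
Reagents that add atoms: none
Why: Ketone reduction by a bulky trialkylborohydride, which avoids the axial trajectory past the axial hydrogens on C1 and C5 and attacks equatorially to give the axial 3α-alcohol (3R); the hindered ester and the alkenes are untouched.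

Step 13
Reactants: 17 methyl (1R,2R,4aR,5S,8aR)-5-{(3E)-5-{[tert-butyl(dimethyl)silyl]oxy}-3-methylpent-3-en-1-yl}-2-hydroxy-1,4a-dimethyl-6-methylidenedecahydronaphthalene-1-carboxylate
Product: 18 methyl (1R,2R,4aR,5S,8aR)-2-(acetyloxy)-5-{(3E)-5-{[tert-butyl(dimethyl)silyl]oxy}-3-methylpent-3-en-1-yl}-1,4a-dimethyl-6-methylidenedecahydronaphthalene-1-carboxylate
Conditions: Ac2O, DMAP, pyridine, 40 °C
Reagents that add atoms: acetic anhydride CC(=O)OC(C)=O
Why: DMAP-catalysed acylation of the hindered axial alcohol with retention at C3.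

Step 14
Reactants: 18 methyl (1R,2R,4aR,5S,8aR)-2-(acetyloxy)-5-{(3E)-5-{[tert-butyl(dimethyl)silyl]oxy}-3-methylpent-3-en-1-yl}-1,4a-dimethyl-6-methylidenedecahydronaphthalene-1-carboxylate
Product: 19 methyl (1R,2R,4aR,5S,8aR)-2-(acetyloxy)-5-[(3E)-5-hydroxy-3-methylpent-3-en-1-yl]-1,4a-dimethyl-6-methylidenedecahydronaphthalene-1-carboxylate
Conditions: HF·pyridine, THF, 0 to 25 °C
Reagents that add atoms: none
Why: Fluoride-driven silyl ether cleavage; the acetate, the methyl ester and both alkenes are stable to buffered HF.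

Step 15
Reactants: 19 methyl (1R,2R,4aR,5S,8aR)-2-(acetyloxy)-5-[(3E)-5-hydroxy-3-methylpent-3-en-1-yl]-1,4a-dimethyl-6-methylidenedecahydronaphthalene-1-carboxylate
Product: 20 methyl (1R,2R,4aR,5S,8aR)-2-(acetyloxy)-5-{2-[(2R,3R)-3-(hydroxymethyl)-2-methyloxiran-2-yl]ethyl}-1,4a-dimethyl-6-methylidenedecahydronaphthalene-1-carboxylate
Conditions: Ti(OiPr)4 (10 mol %), D-(−)-diethyl tartrate (12 mol %), t-BuOOH, 4 Å molecular sieves, CH2Cl2, −20 °C
Reagents that add atoms: tert-butyl hydroperoxide CC(C)(C)OO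
Why: Sharpless asymmetric epoxidation: the titanium tartrate complex epoxidises only the allylic alcohol (the C8 methylidene has no directing hydroxyl), and D-(−)-tartrate delivers oxygen to the face that gives the (2R,3R)-epoxy alcohol from an E-3-methyl-2-alken-1-ol, as it does with geraniol, under reagent control.

Step 16
Reactants: 20 methyl (1R,2R,4aR,5S,8aR)-2-(acetyloxy)-5-{2-[(2R,3R)-3-(hydroxymethyl)-2-methyloxiran-2-yl]ethyl}-1,4a-dimethyl-6-methylidenedecahydronaphthalene-1-carboxylate
Product: 21 methyl (1R,2R,4aR,5S,8aR)-2-(acetyloxy)-5-{2-[(2R,3S)-3-formyl-2-methyloxiran-2-yl]ethyl}-1,4a-dimethyl-6-methylidenedecahydronaphthalene-1-carboxylate (CNP0145900.1)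
Conditions: Dess–Martin periodinane, pyridine, CH2Cl2, 0 to 25 °C
Reagents that add atoms: none
Why: Dess–Martin oxidation of the primary epoxy alcohol under buffered, non-epimerising conditions; the epoxide centres are untouched (the C14 descriptor changes from R to S only through the priority change).

## Compound list

1 | 2,3-dimethylbenzoic acid | Cc1cccc(C(=O)O)c1C | starting material
2 | 6-hydroxy-2,3-dimethylbenzoic acid | Cc1ccc(O)c(C(=O)O)c1C | intermediate
3 | methyl 6-hydroxy-2,3-dimethylbenzoate | Cc1ccc(O)c(C(=O)OC)c1C | intermediate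
4 | ethyl (triphenyl-λ5-phosphanylidene)acetate | CCOC(=O)C=P(c1ccccc1)(c1ccccc1)c1ccccc1 | starting material
5 | ethyl 2-(triphenyl-λ5-phosphanylidene)-3-(trimethylsilyl)propanoate | CCOC(=O)C(C[Si](C)(C)C)=P(c1ccccc1)(c1ccccc1)c1ccccc1 | intermediate
6 | geraniol, (2E)-3,7-dimethylocta-2,6-dien-1-ol | CC(C)=CCC/C(C)=C/CO | starting material
7 | tert-butyl{[(2E)-3,7-dimethylocta-2,6-dien-1-yl]oxy}dimethylsilane | CC(C)=CCC/C(C)=C/CO[Si](C)(C)C(C)(C)C | intermediate
8 | (4E)-6-{[tert-butyl(dimethyl)silyl]oxy}-4-methylhex-4-enal | O=CCC/C(C)=C/CO[Si](C)(C)C(C)(C)C | intermediate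
9 | ethyl (2Z,6E)-8-{[tert-butyl(dimethyl)silyl]oxy}-6-methyl-2-[(trimethylsilyl)methyl]octa-2,6-dienoate | CCOC(=O)/C(C[Si](C)(C)C)=C/CC/C(C)=C/CO[Si](C)(C)C(C)(C)C | intermediate
10 | (2Z,6E)-8-{[tert-butyl(dimethyl)silyl]oxy}-6-methyl-2-[(trimethylsilyl)methyl]octa-2,6-dien-1-ol | OC/C(C[Si](C)(C)C)=C/CC/C(C)=C/CO[Si](C)(C)C(C)(C)C | intermediate
11 | {(2E,6E)-2-(bromomethyl)-8-{[tert-butyl(dimethyl)silyl]oxy}-6-methylocta-2,6-dien-1-yl}(trimethyl)silane | BrC/C(C[Si](C)(C)C)=C/CC/C(C)=C/CO[Si](C)(C)C(C)(C)C | intermediate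
12 | dilithium dianion of 3 (phenoxide plus benzylic carbanion at the 2-methyl) | [Li+].[Li+].[CH2-]c1c(C)ccc([O-])c1C(=O)OC | intermediate
13 | methyl 2-{(3Z,7E)-9-{[tert-butyl(dimethyl)silyl]oxy}-7-methyl-3-[(trimethylsilyl)methyl]nona-3,7-dien-1-yl}-6-hydroxy-3-methylbenzoate | COC(=O)c1c(O)ccc(C)c1CC/C(C[Si](C)(C)C)=C/CC/C(C)=C/CO[Si](C)(C)C(C)(C)C | intermediate
14 | methyl (4aR,5S)-5-{(3E)-5-{[tert-butyl(dimethyl)silyl]oxy}-3-methylpent-3-en-1-yl}-4a-methyl-6-methylidene-2-oxo-2,4a,5,6,7,8-hexahydronaphthalene-1-carboxylate | C=C1CCC2=C(C(=O)OC)C(=O)C=C[C@]2(C)[C@H]1CC/C(C)=C/CO[Si](C)(C)C(C)(C)C | intermediate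
15 | lithium enolate (C3–OLi, C3=C4) of keto ester after reduction of both conjugated alkenes | [Li+].C=C1CC[C@@H]2[C@](C)(CCC([O-])=C2C(=O)OC)[C@H]1CC/C(C)=C/CO[Si](C)(C)C(C)(C)C | intermediate
16 | methyl (1R,4aR,5S,8aR)-5-{(3E)-5-{[tert-butyl(dimethyl)silyl]oxy}-3-methylpent-3-en-1-yl}-1,4a-dimethyl-6-methylidene-2-oxodecahydronaphthalene-1-carboxylate | C=C1CC[C@@H]2[C@](C)(CCC(=O)[C@]2(C)C(=O)OC)[C@H]1CC/C(C)=C/CO[Si](C)(C)C(C)(C)C | intermediate
17 | methyl (1R,2R,4aR,5S,8aR)-5-{(3E)-5-{[tert-butyl(dimethyl)silyl]oxy}-3-methylpent-3-en-1-yl}-2-hydroxy-1,4a-dimethyl-6-methylidenedecahydronaphthalene-1-carboxylate | C=C1CC[C@@H]2[C@](C)(CC[C@@H](O)[C@]2(C)C(=O)OC)[C@H]1CC/C(C)=C/CO[Si](C)(C)C(C)(C)C | intermediate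
18 | methyl (1R,2R,4aR,5S,8aR)-2-(acetyloxy)-5-{(3E)-5-{[tert-butyl(dimethyl)silyl]oxy}-3-methylpent-3-en-1-yl}-1,4a-dimethyl-6-methylidenedecahydronaphthalene-1-carboxylate | C=C1CC[C@@H]2[C@](C)(CC[C@@H](OC(C)=O)[C@]2(C)C(=O)OC)[C@H]1CC/C(C)=C/CO[Si](C)(C)C(C)(C)C | intermediate
19 | methyl (1R,2R,4aR,5S,8aR)-2-(acetyloxy)-5-[(3E)-5-hydroxy-3-methylpent-3-en-1-yl]-1,4a-dimethyl-6-methylidenedecahydronaphthalene-1-carboxylate | C=C1CC[C@@H]2[C@](C)(CC[C@@H](OC(C)=O)[C@]2(C)C(=O)OC)[C@H]1CC/C(C)=C/CO | intermediate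
20 | methyl (1R,2R,4aR,5S,8aR)-2-(acetyloxy)-5-{2-[(2R,3R)-3-(hydroxymethyl)-2-methyloxiran-2-yl]ethyl}-1,4a-dimethyl-6-methylidenedecahydronaphthalene-1-carboxylate | C=C1CC[C@@H]2[C@](C)(CC[C@@H](OC(C)=O)[C@]2(C)C(=O)OC)[C@H]1CC[C@@]1(C)O[C@@H]1CO | intermediate
21 | methyl (1R,2R,4aR,5S,8aR)-2-(acetyloxy)-5-{2-[(2R,3S)-3-formyl-2-methyloxiran-2-yl]ethyl}-1,4a-dimethyl-6-methylidenedecahydronaphthalene-1-carboxylate | C=C1CC[C@@H]2[C@](C)(CC[C@@H](OC(C)=O)[C@]2(C)C(=O)OC)[C@H]1CC[C@@]1(C)O[C@@H]1C=O | target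

## Step count and risk

Total step count: 16. Longest linear sequence: 13 steps (geraniol 6 to 21, steps 4 to 16).

The three steps most likely to fail:

Step 10 is the greatest risk. The ring closure itself has a racemic prototype, but the face selectivity of a chiral λ3-iodane towards a tethered carbon nucleophile at the para position is untested, and ionisation in the fluoroalcohol may erode it. The fallback sets out from 13 and comes back at 14. It gives up reagent control: 13 is cyclised with achiral PhI(OAc)2 in (CF3)2CHOH at −20 °C, where the Z-allylsilane still fixes the relative configuration of C9 and C10. This gives 14 as a racemate together with its mirror image, methyl (4aS,5R)-5-{(3E)-5-{[tert-butyl(dimethyl)silyl]oxy}-3-methylpent-3-en-1-yl}-4a-methyl-6-methylidene-2-oxo-2,4a,5,6,7,8-hexahydronaphthalene-1-carboxylate F1. The racemate is resolved by preparative supercritical-fluid chromatography on a cellulose carbamate phase, and 14 re-enters at step 11.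

Step 11 is next. The second conjugated alkene (C1=C2) sits in an enolate-bearing ring and may resist electron transfer, and prolonged exposure to the metal endangers the allylic silyl ether and invites reductive ring opening at C9–C10. The fallback sets out from 14 and comes back at 16. It separates the two reductions by mechanism: 14 is treated with only 2.2 equiv of Li in NH3/THF without a proton donor and then with MeI, which reduces and methylates only the alkylidene keto ester. This gives the C1=C2 enone methyl (1R,4aR,5S,8aR)-5-{(3E)-5-{[tert-butyl(dimethyl)silyl]oxy}-3-methylpent-3-en-1-yl}-1,4a-dimethyl-6-methylidene-2-oxo-1,2,4a,5,6,7,8,8a-octahydronaphthalene-1-carboxylate F2. Its remaining enone is then reduced by hydride conjugate addition with [(Ph3P)CuH]6 in benzene at 25 °C. This creates no stereocentre and leaves the isolated alkenes alone, and gives 16.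

Step 9 is the third. The phenoxide lowers the acidity of the ortho methyl and twists the ester, so dianion formation may be incomplete or O-alkylation may compete. The fallback sets out from 2 and comes back at 13. Phenol and acid are tied together with acetone, (CF3CO)2O and CF3CO2H as the acetonide 2,2,5,6-tetramethyl-4H-1,3-benzodioxin-4-one F3, whose planar lactone gives clean lateral lithiation with LiN(i-Pr)2 at −78 °C. Alkylation with 11 gives 5-{(3Z,7E)-9-{[tert-butyl(dimethyl)silyl]oxy}-7-methyl-3-[(trimethylsilyl)methyl]nona-3,7-dien-1-yl}-2,2,6-trimethyl-4H-1,3-benzodioxin-4-one F4, and NaOMe in MeOH opens the dioxinone to the methyl salicylate 13.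

Further compounds
F1 | step 10 | methyl (4aS,5R)-5-{(3E)-5-{[tert-butyl(dimethyl)silyl]oxy}-3-methylpent-3-en-1-yl}-4a-methyl-6-methylidene-2-oxo-2,4a,5,6,7,8-hexahydronaphthalene-1-carboxylate (enantiomer of 14) | C=C1CCC2=C(C(=O)OC)C(=O)C=C[C@@]2(C)[C@@H]1CC/C(C)=C/CO[Si](C)(C)C(C)(C)C
F2 | step 11 | methyl (1R,4aR,5S,8aR)-5-{(3E)-5-{[tert-butyl(dimethyl)silyl]oxy}-3-methylpent-3-en-1-yl}-1,4a-dimethyl-6-methylidene-2-oxo-1,2,4a,5,6,7,8,8a-octahydronaphthalene-1-carboxylate | C=C1CC[C@@H]2[C@](C)(C=CC(=O)[C@]2(C)C(=O)OC)[C@H]1CC/C(C)=C/CO[Si](C)(C)C(C)(C)C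
F3 | step 9 | 2,2,5,6-tetramethyl-4H-1,3-benzodioxin-4-one | CC1(C)OC(=O)c2c(C)c(C)ccc2O1
F4 | step 9 | 5-{(3Z,7E)-9-{[tert-butyl(dimethyl)silyl]oxy}-7-methyl-3-[(trimethylsilyl)methyl]nona-3,7-dien-1-yl}-2,2,6-trimethyl-4H-1,3-benzodioxin-4-one | CC1(C)OC(=O)c2c(CC/C(C[Si](C)(C)C)=C/CC/C(C)=C/CO[Si](C)(C)C(C)(C)C)c(C)ccc2O1
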